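**Retrosynthetic overview**
1. Zeylenone (24) has one ring, a cyclohex-3-en-2-one (C1–C6; C7 is the CH2OBz carbon on C1). The strategy rests on the adjacent carbinol carbons C1 (fully substituted, bearing C7) and C6, whose hydroxyls are cis on the six-membered ring: the retron of a ketone–aldehyde pinacol coupling.
2. Endgame from cis-diol 17: acetonide on O1/O6, both 4-methoxybenzyl (PMB) ethers (O5, O7) exchanged for benzoates, C2 silyl ether turned into the ketone, acetonide removed.
3. The only ring is formed in step 10: the C1–C6 bond is made by SmI2 ketyl coupling of the Z keto-aldehyde 16.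
4. 16 comes from an alkyne diol by semi-hydrogenation and double oxidation. The C2–C3 bond is made by Felkin-type addition of alkyne 5 (C3–C6, from (S)-glyceraldehyde acetonide and the Ohira–Bestmann reagent) to (R)-glyceraldehyde acetonide (C2, C1, C7); the C1 centre only relays chirality to C2 and is then oxidized.
5. Protecting groups: a 4-methoxybenzylidene acetal opened with i-Bu2AlH gives O5-PMB/O6-H. C7 is carried through the ring closure as a PMB ether, not as the benzoate, because SmI2 would cleave an α-benzoyloxy ketone reductively before it couples.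

Key step: step 10

Remark: atoms are numbered as in zeylenone throughout (C1 carbinol carbon bearing C7, C2 ketone carbon, C3=C4, C5, C6); compounds 5 and 7–10 are mixtures of epimers at the 4-methoxybenzylidene acetal carbon, which disappears in step 5.

**Step 1**
Reactants: 1 (S)-glyceraldehyde acetonide; 2 dimethyl (1-diazo-2-oxopropyl)phosphonate
Product: 3 (4R)-4-ethynyl-2,2-dimethyl-1,3-dioxolane
Conditions: K2CO3, MeOH, 0 → 23 °C (volatile product kept as a concentrated solution)
Reagents that add atoms: dimethyl (1-diazo-2-oxopropyl)phosphonate (2), CC(=O)C(=[N+]=[N-])P(=O)(OC)OC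
Why: Ohira–Bestmann (Seyferth–Gilbert) homologation, in which methoxide cleaves the acetyl group of 2 and the diazomethylphosphonate anion adds to the aldehyde, loses dimethyl phosphate and N2 and rearranges to the terminal alkyne, under carbonate conditions mild enough to keep the α-alkoxy stereocentre (the later C5), whose descriptor changes only through the priority rules.

**Step 2**
Reactants: 3 (4R)-4-ethynyl-2,2-dimethyl-1,3-dioxolane
Product: 5 (4R)-4-ethynyl-2-(4-methoxyphenyl)-1,3-dioxolane (both acetal epimers), via (2R)-but-3-yne-1,2-diol 4 (not isolated)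
Conditions: p-TsOH·H2O (cat.), MeOH, 23 °C; evaporate; 4-MeOC6H4CH(OMe)2, CSA (cat.), CH2Cl2, 23 °C
Reagents that add atoms: 4-methoxybenzaldehyde dimethyl acetal, COc1ccc(C(OC)OC)cc1
Why: acid-catalysed acetal exchange (transacetalization), in which methanolysis frees the 1,2-diol and the aryl-stabilised 4-methoxybenzylidene acetal then forms with loss of methanol, without touching the stereocentre.

**Step 3**
Reactants: 5 (4R)-4-ethynyl-2-(4-methoxyphenyl)-1,3-dioxolane; 6 (R)-glyceraldehyde acetonide
Product: 9 (1S)-1-[(4R)-2,2-dimethyl-1,3-dioxolan-4-yl]-3-[(4R)-2-(4-methoxyphenyl)-1,3-dioxolan-4-yl]prop-2-yn-1-ol (anti adduct), via lithium acetylide 7 (not isolated), via alkynyltitanium triisopropoxide 8 (not isolated)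
Conditions: n-BuLi, THF, −78 °C; ClTi(Oi-Pr)3, −78 → −40 °C; 6, −78 → 0 °C
Reagents that add atoms: none
Why: 1,2-addition of an alkynyl metal to an α-alkoxy aldehyde under Felkin–Anh (non-chelation) control, the weakly Lewis acidic alkynyltitanium attacking the face anti to the C1–O bond, which should give mainly the anti (S) carbinol at C2; the minor syn epimer is removed by chromatography.

**Step 4**
Reactants: 9 anti propargylic alcohol
Product: 10 tert-butyldimethylsilyl ether of 9 at O2
Conditions: TBSCl, imidazole, DMF, 23 °C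
Reagents that add atoms: tert-butyldimethylsilyl chloride, CC(C)(C)[Si](C)(C)Cl
Why: standard silylation of the only free hydroxyl, with the chloride/imidazole pair chosen over a silyl triflate so that neither acetal is opened.

**Step 5**
Reactants: 10 silyl ether
Product: 11 (2R,5S)-5-(tert-butyldimethylsilyloxy)-5-[(4R)-2,2-dimethyl-1,3-dioxolan-4-yl]-2-(4-methoxybenzyloxy)pent-3-yn-1-ol (O5-PMB, free C6 hydroxyl)
Conditions: i-Bu2AlH, CH2Cl2, −78 → 0 °C
Reagents that add atoms: none
Why: regioselective reductive opening of a 4-methoxybenzylidene acetal, in which aluminium binds the less hindered primary oxygen, that C–O bond breaks and hydride adds to the oxocarbenium ion, so the PMB group should stay on the secondary C5 oxygen while the isopropylidene acetal, silyl ether and alkyne are inert at low temperature.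

**Step 6**
Reactants: 11 primary alcohol
Product: 12 (2R,3S,6R)-3-(tert-butyldimethylsilyloxy)-6-(4-methoxybenzyloxy)hept-4-yne-1,2,7-triol
Conditions: AcOH–THF–H2O (3:1:1), 35 °C
Reagents that add atoms: none
Why: mild aqueous acid hydrolysis of the terminal isopropylidene acetal, conditions that a secondary tert-butyldimethylsilyl ether and a PMB ether should survive.

**Step 7**
Reactants: 12 triol
Product: 14 (2R,5S,6R)-5-(tert-butyldimethylsilyloxy)-2,7-bis(4-methoxybenzyloxy)hept-3-yne-1,6-diol (new PMB ether on O7), via dibutylstannylene acetal 13 (not isolated)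
Conditions: Bu2SnO, toluene, reflux (Dean–Stark); then 4-MeOC6H4CH2Cl, Bu4NI (cat.), toluene, 80 °C
Reagents that add atoms: 4-methoxybenzyl chloride, COc1ccc(CCl)cc1
Why: stannylene-acetal-mediated regioselective monoalkylation, in which tin forms the five-membered acetal only with the C1/C7 1,2-diol and activates its primary oxygen toward the benzylic halide, while the isolated C6 hydroxyl is not activated (the same diol recognition as in tin-mediated selective acylation and sulfonylation of glycols beside other primary alcohols).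

**Step 8**
Reactants: 14 alkyne diol
Product: 15 (2R,3Z,5S,6R)-5-(tert-butyldimethylsilyloxy)-2,7-bis(4-methoxybenzyloxy)hept-3-ene-1,6-diol
Conditions: H2 (1 atm), Pd/CaCO3 poisoned with Pb(OAc)2, quinoline, EtOAc, 23 °C
Reagents that add atoms: none
Why: Lindlar semi-hydrogenation, syn delivery of H2 on the poisoned palladium surface, which should give the Z alkene without over-reduction or hydrogenolysis of the benzylic ethers.

**Step 9**
Reactants: 15 Z-alkene diol
Product: 16 (2R,3Z,5S)-5-(tert-butyldimethylsilyloxy)-2,7-bis(4-methoxybenzyloxy)-6-oxohept-3-enal (C1 ketone, C6 aldehyde)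
Conditions: Dess–Martin periodinane, CH2Cl2, 0 → 23 °C; filtered, concentrated cold and used at once
Reagents that add atoms: none
Why: Dess–Martin oxidation of the secondary C1 and the primary C6 alcohol in one operation without amine base, chosen over a Swern oxidation so that the two β,γ-unsaturated α-oxy carbonyl groups neither epimerize at C2/C5 nor move into conjugation.

**Step 10**
Reactants: 16 Z keto-aldehyde
Product: 17 (1S,2S,5R,6S)-2-(tert-butyldimethylsilyloxy)-5-(4-methoxybenzyloxy)-1-[(4-methoxybenzyloxy)methyl]cyclohex-3-ene-1,6-diol (OH-1 and OH-6 cis, both trans to O2 and O5)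
Conditions: SmI2 (3 equiv), t-BuOH (3 equiv), THF, −78 → −40 °C
Reagents that add atoms: none
Why: SmI2 (divalent samarium) transfers one electron to the aldehyde, the less hindered and more easily reduced carbonyl, and the ketyl at C6, bound to trivalent samarium, adds to the C1 ketone held on the same metal; a second electron transfer gives the samarium diolate, which t-BuOH and the work-up protonate. The closest known reaction type is the SmI2 pinacol cyclization of sugar-derived 1,6-dicarbonyl compounds to cis-cyclitol diols. The cyclohexene ring closes in a 6-exo-trig mode by attack of the C6 ketyl carbon on the C1 carbonyl carbon, the Z alkene holding the two carbonyl groups within bonding distance. The cis relation of the new C1 and C6 hydroxyls should follow from one samarium bridging both oxygens in the transition state; their face should follow from the C2 silyl ether and the C5 PMB ether, which lie on one face of the Z alkene (allylic strain keeps both C–H bonds in the alkene plane) and push the metal-bound oxygens to the other face. The step needs aldehyde-first reduction without loss of an α-oxygen substituent, which is secured by having only ether groups next to both carbonyls, by the low temperature and by leaving out HMPA.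

**Step 11**
Reactants: 17 cis-diol
Product: 18 1,6-O-isopropylidene acetal of 17 (1S,2S,5R,6S)
Conditions: Me2C(OMe)2, PPTS (cat.), CH2Cl2, 23 °C
Reagents that add atoms: 2,2-dimethoxypropane, COC(C)(C)OC
Why: acid-catalysed acetonide formation, possible because the C1 and C6 hydroxyls are cis, which masks both before the ether-to-ester exchange.

**Step 12**
Reactants: 18 acetonide
Product: 19 (1S,2S,5R,6S)-2-(tert-butyldimethylsilyloxy)-1-(hydroxymethyl)-1,6-O-isopropylidenecyclohex-3-ene-1,5,6-triol (free O5-H and O7-H)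
Conditions: DDQ, CH2Cl2–pH 7 buffer (10:1), 0 °C
Reagents that add atoms: none
Why: oxidative cleavage of both PMB ethers (hydride abstraction by DDQ, hydrolysis of the oxocarbenium ions to 4-methoxybenzaldehyde) in a buffered two-phase system that should leave the silyl ether, the acetonide and the alkene untouched.

**Step 13**
Reactants: 19 diol; 20 benzoyl chloride
Product: 21 5,7-di-O-benzoate of 19 (1S,2S,5R,6S)
Conditions: BzCl, pyridine, DMAP (cat.), CH2Cl2, 0 → 23 °C
Reagents that add atoms: benzoyl chloride (20), O=C(Cl)c1ccccc1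
Why: DMAP-catalysed acylation of the primary C7 and the allylic C5 hydroxyl, the only free hydroxyls, which installs both benzoates of the target at once.

**Step 14**
Reactants: 21 dibenzoate
Product: 22 C2 alcohol (1R,2S,5R,6S; descriptor at C1 changes by priority only): 5,7-di-O-benzoyl-1,6-O-isopropylidene-1-(hydroxymethyl)cyclohex-3-ene-1,2,5,6-tetrol
Conditions: HF·pyridine, pyridine, THF, 0 → 23 °C
Reagents that add atoms: none
Why: fluoride-mediated desilylation under buffered, weakly acidic conditions, chosen over Bu4NF to avoid base-induced benzoate migration from O7 to the freed O2.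

**Step 15**
Reactants: 22 allylic alcohol
Product: 23 zeylenone 1,6-acetonide (1S,5R,6S)
Conditions: Dess–Martin periodinane, CH2Cl2, 23 °C
Reagents that add atoms: none
Why: Dess–Martin oxidation of the allylic C2 alcohol to the enone; C1 is fully substituted, so the new ketone can neither epimerize nor eliminate toward C1.

**Step 16**
Reactants: 23 enone acetonide
Product: 24 zeylenone (1S,5R,6S)
Conditions: TFA–H2O (9:1), 0 °C
Reagents that add atoms: none
Why: acid hydrolysis of the isopropylidene acetal, which the benzoates and the enone should tolerate, frees the cis C1/C6 diol.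

**Compound list**
1 | (S)-glyceraldehyde acetonide, (4S)-2,2-dimethyl-1,3-dioxolane-4-carbaldehyde | O=C[C@@H]1COC(C)(C)O1 | starting material
2 | dimethyl (1-diazo-2-oxopropyl)phosphonate | CC(=O)C(=[N+]=[N-])P(=O)(OC)OC | starting material
3 | (4R)-4-ethynyl-2,2-dimethyl-1,3-dioxolane | C#C[C@@H]1COC(C)(C)O1 | intermediate
4 | (2R)-but-3-yne-1,2-diol | C#C[C@@H](O)CO | intermediate
5 | (4R)-4-ethynyl-2-(4-methoxyphenyl)-1,3-dioxolane, both acetal epimers | C#C[C@@H]1COC(c2ccc(OC)cc2)O1 | intermediate
6 | (R)-glyceraldehyde acetonide, (4R)-2,2-dimethyl-1,3-dioxolane-4-carbaldehyde | O=C[C@H]1COC(C)(C)O1 | starting material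
7 | lithium acetylide of 5 | [Li]C#C[C@@H]1COC(c2ccc(OC)cc2)O1 | intermediate
8 | alkynyltitanium triisopropoxide from 5 | CC(C)O[Ti](OC(C)C)(OC(C)C)C#C[C@@H]1COC(c2ccc(OC)cc2)O1 | intermediate
9 | (1S)-1-[(4R)-2,2-dimethyl-1,3-dioxolan-4-yl]-3-[(4R)-2-(4-methoxyphenyl)-1,3-dioxolan-4-yl]prop-2-yn-1-ol | CC1(C)OC[C@@H](O1)[C@@H](O)C#C[C@@H]1COC(c2ccc(OC)cc2)O1 | intermediate
10 | tert-butyldimethylsilyl ether of 9 | CC1(C)OC[C@@H](O1)[C@@H](O[Si](C)(C)C(C)(C)C)C#C[C@@H]1COC(c2ccc(OC)cc2)O1 | intermediate
11 | (2R,5S)-5-(tert-butyldimethylsilyloxy)-5-[(4R)-2,2-dimethyl-1,3-dioxolan-4-yl]-2-(4-methoxybenzyloxy)pent-3-yn-1-ol | CC1(C)OC[C@@H](O1)[C@@H](O[Si](C)(C)C(C)(C)C)C#C[C@@H](OCc1ccc(OC)cc1)CO | intermediate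
12 | (2R,3S,6R)-3-(tert-butyldimethylsilyloxy)-6-(4-methoxybenzyloxy)hept-4-yne-1,2,7-triol | OC[C@@H](O)[C@@H](O[Si](C)(C)C(C)(C)C)C#C[C@@H](OCc1ccc(OC)cc1)CO | intermediate
13 | 1,2-O-dibutylstannylene acetal of 12 (tin on O7 and O1) | CCCC[Sn]1(CCCC)OC[C@@H](O1)[C@@H](O[Si](C)(C)C(C)(C)C)C#C[C@@H](OCc1ccc(OC)cc1)CO | intermediate
14 | (2R,5S,6R)-5-(tert-butyldimethylsilyloxy)-2,7-bis(4-methoxybenzyloxy)hept-3-yne-1,6-diol | COc1ccc(COC[C@@H](O)[C@@H](O[Si](C)(C)C(C)(C)C)C#C[C@@H](OCc2ccc(OC)cc2)CO)cc1 | intermediate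
15 | (2R,3Z,5S,6R)-5-(tert-butyldimethylsilyloxy)-2,7-bis(4-methoxybenzyloxy)hept-3-ene-1,6-diol | COc1ccc(COC[C@@H](O)[C@@H](O[Si](C)(C)C(C)(C)C)/C=C\[C@@H](OCc2ccc(OC)cc2)CO)cc1 | intermediate
16 | (2R,3Z,5S)-5-(tert-butyldimethylsilyloxy)-2,7-bis(4-methoxybenzyloxy)-6-oxohept-3-enal | COc1ccc(COCC(=O)[C@@H](O[Si](C)(C)C(C)(C)C)/C=C\[C@@H](OCc2ccc(OC)cc2)C=O)cc1 | intermediate
17 | (1S,2S,5R,6S)-2-(tert-butyldimethylsilyloxy)-5-(4-methoxybenzyloxy)-1-[(4-methoxybenzyloxy)methyl]cyclohex-3-ene-1,6-diol | COc1ccc(COC[C@@]2(O)[C@@H](O[Si](C)(C)C(C)(C)C)C=C[C@@H](OCc3ccc(OC)cc3)[C@@H]2O)cc1 | intermediate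
18 | 1,6-O-isopropylidene acetal of 17 | COc1ccc(COC[C@@]2(O3)[C@@H](O[Si](C)(C)C(C)(C)C)C=C[C@@H](OCc4ccc(OC)cc4)[C@@H]2OC3(C)C)cc1 | intermediate
19 | 5,7-diol: 1,6-acetonide of (1S,2S,5R,6S)-2-(tert-butyldimethylsilyloxy)-1-(hydroxymethyl)cyclohex-3-ene-1,5,6-triol | OC[C@@]1(O2)[C@@H](O[Si](C)(C)C(C)(C)C)C=C[C@@H](O)[C@@H]1OC2(C)C | intermediate
20 | benzoyl chloride | O=C(Cl)c1ccccc1 | starting material
21 | 5,7-di-O-benzoate of 19 | O=C(OC[C@@]1(O2)[C@@H](O[Si](C)(C)C(C)(C)C)C=C[C@@H](OC(=O)c3ccccc3)[C@@H]1OC2(C)C)c1ccccc1 | intermediate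
22 | C2 alcohol, desilylated 21 (1R,2S,5R,6S) | O=C(OC[C@@]1(O2)[C@@H](O)C=C[C@@H](OC(=O)c3ccccc3)[C@@H]1OC2(C)C)c1ccccc1 | intermediate
23 | zeylenone 1,6-acetonide | O=C(OC[C@@]1(O2)C(=O)C=C[C@@H](OC(=O)c3ccccc3)[C@@H]1OC2(C)C)c1ccccc1 | intermediate
24 | zeylenone, (1S,5R,6S) | O=C(OC[C@@]1(O)C(=O)C=C[C@@H](OC(=O)c2ccccc2)[C@@H]1O)c1ccccc1 | target

**Step count**
Total: 16 steps. Longest linear sequence: 16 steps (1 → 24); 6 enters at step 3 and 20 at step 13.

**Steps most likely to fail**

1. Step 10. What may go wrong: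
- a second electron transfer to a ketyl followed by β-elimination of an α-oxygen substituent (reductive deoxygenation);
- simple reduction of the aldehyde;
- ring closure on the wrong face;
- migration of the β,γ double bond of 16 into conjugation, or epimerization at C2/C5, before the C–C bond forms.

Fallback (the ring is closed on the saturated chain and the C3=C4 bond is introduced afterwards by dehydrogenation of the C2 ketone). It sets out from 15 and comes back at 23.
- Diimide (2-nitrobenzenesulfonylhydrazide, Et3N, CH2Cl2) saturates the alkene to the 3,4-dihydro diol F1.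
- Dess–Martin oxidation gives the saturated keto-aldehyde F2, which has no β,γ-unsaturation and can be purified.
- SmI2/t-BuOH in THF closes the ring to the cyclohexane cis-1,6-diol F3, with the same sense of induction from the C2 and C5 ethers.
- The chemistry of steps 11–15 then gives in turn the acetonide F4, the 5,7-diol F5 (DDQ), the dibenzoate F6, the C2 alcohol F7 (HF·pyridine) and the cyclohexanone F8 (Dess–Martin).
- Because C1 is fully substituted, F8 can enolize only toward C3: TMSOTf/Et3N gives the trimethylsilyl enol ether F9, and Saegusa–Ito oxidation with Pd(OAc)2 in MeCN installs the C3=C4 bond to give 23.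

2. Step 7. What may go wrong: loss of regioselectivity, that is alkylation of the isolated C6 hydroxyl or double alkylation, when tin exchanges among the three hydroxyls.

Fallback (the C6 hydroxyl is blocked before the diol is freed). It sets out from 11 and comes back at 14.
- PivCl/pyridine gives the C6 pivalate F10.
- AcOH–THF–H2O removes the acetonide to give the diol F11.
- Bu2SnO forms the stannylene acetal F12, and 4-methoxybenzyl chloride/Bu4NI then gives the O7-PMB ether F13, with no competing hydroxyl.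
- i-Bu2AlH in CH2Cl2 at −78 °C cleaves the pivalate to give 14.

3. Step 3. What may go wrong: poor facial selectivity in the addition to the aldehyde, so that a large share of the syn C2 epimer forms.

Fallback (C2 is set by SN2 inversion, not by facial selectivity, so all material converges). It sets out from the product mixture of step 3 (made from 5 and 6) and comes back at 9.
- The syn carbinol F14 is separated.
- Mitsunobu reaction (4-nitrobenzoic acid, PPh3, DIAD, THF) converts it with inversion into the anti 4-nitrobenzoate F15.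
- K2CO3/MeOH cleaves the ester to give 9.

**Further compounds**
F1 | step 10 | 3,4-dihydro analogue of 15 (saturated diol) | COc1ccc(COC[C@@H](O)[C@@H](O[Si](C)(C)C(C)(C)C)CC[C@@H](OCc2ccc(OC)cc2)CO)cc1
F2 | step 10 | 3,4-dihydro analogue of 16 (saturated keto-aldehyde) | COc1ccc(COCC(=O)[C@@H](O[Si](C)(C)C(C)(C)C)CC[C@@H](OCc2ccc(OC)cc2)C=O)cc1
F3 | step 10 | 3,4-dihydro analogue of 17 (cyclohexane cis-1,6-diol) | COc1ccc(COC[C@@]2(O)[C@@H](O[Si](C)(C)C(C)(C)C)CC[C@@H](OCc3ccc(OC)cc3)[C@@H]2O)cc1
F4 | step 10 | 3,4-dihydro analogue of 18 (acetonide) | COc1ccc(COC[C@@]2(O3)[C@@H](O[Si](C)(C)C(C)(C)C)CC[C@@H](OCc4ccc(OC)cc4)[C@@H]2OC3(C)C)cc1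
F5 | step 10 | 3,4-dihydro analogue of 19 (5,7-diol) | OC[C@@]1(O2)[C@@H](O[Si](C)(C)C(C)(C)C)CC[C@@H](O)[C@@H]1OC2(C)C
F6 | step 10 | 3,4-dihydro analogue of 21 (dibenzoate) | O=C(OC[C@@]1(O2)[C@@H](O[Si](C)(C)C(C)(C)C)CC[C@@H](OC(=O)c3ccccc3)[C@@H]1OC2(C)C)c1ccccc1
F7 | step 10 | 3,4-dihydro analogue of 22 (C2 alcohol) | O=C(OC[C@@]1(O2)[C@@H](O)CC[C@@H](OC(=O)c3ccccc3)[C@@H]1OC2(C)C)c1ccccc1
F8 | step 10 | 3,4-dihydro analogue of 23 (cyclohexanone) | O=C(OC[C@@]1(O2)C(=O)CC[C@@H](OC(=O)c3ccccc3)[C@@H]1OC2(C)C)c1ccccc1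
F9 | step 10 | trimethylsilyl enol ether of F8 (C2=C3) | O=C(OC[C@@]1(O2)C(O[Si](C)(C)C)=CC[C@@H](OC(=O)c3ccccc3)[C@@H]1OC2(C)C)c1ccccc1
F10 | step 7 | C6 pivalate of 11 | CC1(C)OC[C@@H](O1)[C@@H](O[Si](C)(C)C(C)(C)C)C#C[C@@H](OCc1ccc(OC)cc1)COC(=O)C(C)(C)C
F11 | step 7 | C6 pivalate of triol 12 (free C1/C7 diol) | OC[C@@H](O)[C@@H](O[Si](C)(C)C(C)(C)C)C#C[C@@H](OCc1ccc(OC)cc1)COC(=O)C(C)(C)C
F12 | step 7 | dibutylstannylene acetal of F11 | CCCC[Sn]1(CCCC)OC[C@@H](O1)[C@@H](O[Si](C)(C)C(C)(C)C)C#C[C@@H](OCc1ccc(OC)cc1)COC(=O)C(C)(C)C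
F13 | step 7 | C6 pivalate of 14 | COc1ccc(COC[C@@H](O)[C@@H](O[Si](C)(C)C(C)(C)C)C#C[C@@H](OCc2ccc(OC)cc2)COC(=O)C(C)(C)C)cc1
F14 | step 3 | syn (1R) carbinol epimer of 9 | CC1(C)OC[C@@H](O1)[C@H](O)C#C[C@@H]1COC(c2ccc(OC)cc2)O1
F15 | step 3 | 4-nitrobenzoate of 9 (anti, after inversion) | CC1(C)OC[C@@H](O1)[C@@H](OC(=O)c1ccc([N+](=O)[O-])cc1)C#C[C@@H]1COC(c2ccc(OC)cc2)O1
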